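**Retrosynthetic overview**
1. Target 14 ⇐ (hydrogenolysis) dibenzyl ether 13 ⇐ (LiAlH4) cis-fused furofuranone 12, whose lactone ring hides both the C7 carbinol and the C9' CH2OH.
2. 12 ⇐ bridgehead allyl ester 10 by deallylation/decarboxylation.
3. Key step: 10 ⇐ epoxy alcohol 5 + arylidene malonate 7 by an oxa-Michael / 5-exo epoxide opening / lactonization domino that closes the oxolane and then the γ-lactone in one flask.
4. 5 ⇐ Sharpless epoxidation of O-benzylconiferyl alcohol 4 (from O-benzylvanillin 1 by Wittig, then i-Bu2AlH); 7 ⇐ Knoevenagel of 1 with diallyl malonate 6.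
5. Ring order: oxirane (step 3), then oxolane and lactone together (step 5); the lactone is opened again in step 7.

Assumption: lignan numbering is used (C7/C8/C9 = carbinol arm, C7'/C8'/C9' = aryl-oxolane side), and O-benzylvanillin 1, ylide 2 and diallyl malonate 6 are taken as cheap commercial materials.

Step 1
Reactants: 1 4-(benzyloxy)-3-methoxybenzaldehyde; 2 ethyl (triphenylphosphoranylidene)acetate
Product: 3 ethyl (2E)-3-[4-(benzyloxy)-3-methoxyphenyl]prop-2-enoate
Conditions: PhMe, 80 °C
Reagents that add atoms: none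
Why: Wittig olefination with a stabilized ylide gives the E-cinnamate almost exclusively, and no stereocenter is formed.

Step 2
Reactants: 3 ethyl (2E)-3-[4-(benzyloxy)-3-methoxyphenyl]prop-2-enoate
Product: 4 (2E)-3-[4-(benzyloxy)-3-methoxyphenyl]prop-2-en-1-ol
Conditions: i-Bu2AlH (2.5 equiv), CH2Cl2, −78 → 0 °C; aq. KNaC4H4O6 work-up
Reagents that add atoms: none
Why: 1,2-reduction of the conjugated ester by i-Bu2AlH gives the E-allylic alcohol without touching the alkene or the benzyl ether.

Step 3
Reactants: 4 (2E)-3-[4-(benzyloxy)-3-methoxyphenyl]prop-2-en-1-ol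
Product: 5 [(2S,3S)-3-[4-(benzyloxy)-3-methoxyphenyl]oxiran-2-yl]methanol
Conditions: Ti(OiPr)4 (10 mol %), L-(+)-diisopropyl tartrate (14 mol %), t-BuOOH (2 equiv, in decane), 4 Å MS, CH2Cl2, −25 °C; aq. NaOH/NaCl work-up; Et3N-deactivated SiO2
Reagents that add atoms: tert-butyl hydroperoxide CC(C)(C)OO
Why: Sharpless asymmetric epoxidation, in which the L-(+)-tartrate/titanium catalyst delivers oxygen to the face of the E-allylic alcohol that gives the (2S,3S)-trans-epoxide, setting C7 and the precursor of C8 under catalyst control (about 90–95% ee expected).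

Step 4
Reactants: 1 4-(benzyloxy)-3-methoxybenzaldehyde; 6 diallyl propanedioate
Product: 7 diallyl 2-{[4-(benzyloxy)-3-methoxyphenyl]methylidene}propanedioate
Conditions: piperidine (10 mol %), AcOH (10 mol %), PhMe, reflux, Dean–Stark
Reagents that add atoms: none
Why: Knoevenagel condensation driven by azeotropic removal of water, with no stereochemical issue because the malonate is symmetrical.

Step 5
Reactants: 5 [(2S,3S)-3-[4-(benzyloxy)-3-methoxyphenyl]oxiran-2-yl]methanol; 7 diallyl 2-{[4-(benzyloxy)-3-methoxyphenyl]methylidene}propanedioate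
Product: 10 allyl (3R,3aR,6R,6aS)-3,6-bis[4-(benzyloxy)-3-methoxyphenyl]-1-oxotetrahydro-1H,3H-furo[3,4-c]furan-6a(6H)-carboxylate, via oxa-Michael adduct enolate 8 (not isolated), via oxolane alkoxide 9 (not isolated)
Conditions: 7 (1.2 equiv), KOt-Bu (0.3 equiv), THF, −40 → 25 °C (40 °C to finish); AcOH quench; chromatography
Reagents that add atoms: none
Why: Proposed new method: the alkoxide of 5 adds reversibly to 7 (oxa-Michael), malonate enolate 8 opens the tethered oxirane at C8 in a 5-exo-tet SN2 step with inversion while the C7–O bond is untouched (so C7 keeps its Sharpless configuration), and alkoxide 9 lactonizes onto the cis allyl ester, which forces the cis ring fusion and places the C7 aryl endo (the arrangement that becomes 7R,8R); C7' is selected under Curtin–Hammett conditions through a chair-like transition state with the aryl pseudo-equatorial, which should favour the needed 2,4-trans oxolane (estimated 3–5:1, not guaranteed; minor epimer removed by chromatography); the closest known reaction types are Michael-initiated ring closure of arylidene malonates with 2-haloethanols to 2-aryloxolane-3,3-dicarboxylates and malonate epoxide-opening/lactonization to γ-lactones.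

Step 6
Reactants: 10 allyl (3R,3aR,6R,6aS)-3,6-bis[4-(benzyloxy)-3-methoxyphenyl]-1-oxotetrahydro-1H,3H-furo[3,4-c]furan-6a(6H)-carboxylate
Product: 12 (3R,3aR,6S,6aS)-3,6-bis[4-(benzyloxy)-3-methoxyphenyl]tetrahydro-1H,3H-furo[3,4-c]furan-1-one, via bridgehead carboxylic acid 11 (not isolated)
Conditions: Pd(PPh3)4 (5 mol %), HCO2H (2 equiv), Et3N (2.5 equiv), THF, 25 °C; then PhMe, 100 °C
Reagents that add atoms: none
Why: Tsuji-type deallylation by zerovalent palladium (π-allyl intermediate reduced by formate) gives the malonic-type acid 11, which decarboxylates on warming, and protonation at C8' can only give the cis-fused bicycle, so C8' is set by the ring fusion while C7, C8 and C7' are untouched under these neutral conditions.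

Step 7
Reactants: 12 (3R,3aR,6S,6aS)-3,6-bis[4-(benzyloxy)-3-methoxyphenyl]tetrahydro-1H,3H-furo[3,4-c]furan-1-one
Product: 13 [(2S,3R,4R)-2-[4-(benzyloxy)-3-methoxyphenyl]-4-[(R)-[4-(benzyloxy)-3-methoxyphenyl](hydroxy)methyl]oxolan-3-yl]methanol
Conditions: LiAlH4 (1.5 equiv), THF, 0 → 25 °C; H2O/aq. NaOH work-up (no acid)
Reagents that add atoms: none
Why: hydride reduction of the γ-lactone to the 1,4-diol (precedented for furofuranones) breaks only the acyl C–O bond, so the C7–O bond and all four stereocenters are carried over unchanged, giving 7R.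

Step 8
Reactants: 13 [(2S,3R,4R)-2-[4-(benzyloxy)-3-methoxyphenyl]-4-[(R)-[4-(benzyloxy)-3-methoxyphenyl](hydroxy)methyl]oxolan-3-yl]methanol
Product: 14 [(2S,3R,4R)-2-(4-hydroxy-3-methoxyphenyl)-4-[(R)-hydroxy(4-hydroxy-3-methoxyphenyl)methyl]oxolan-3-yl]methanol
Conditions: H2 (1 atm), 10% Pd/C, EtOAc, 25 °C, stopped at full conversion
Reagents that add atoms: none
Why: catalytic hydrogenolysis cleaves the two aryl benzyl ethers much faster than the secondary benzylic alcohol or the benzylic oxolane C–O bond in neutral EtOAc (as used for lariciresinol-type lignans and lignin models), and no stereocenter is touched.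

**Compound list**
1 | 4-(benzyloxy)-3-methoxybenzaldehyde (O-benzylvanillin) | O=Cc1ccc(OCc2ccccc2)c(OC)c1 | starting material
2 | ethyl (triphenylphosphoranylidene)acetate | CCOC(=O)C=P(c1ccccc1)(c1ccccc1)c1ccccc1 | starting material
3 | ethyl (2E)-3-[4-(benzyloxy)-3-methoxyphenyl]prop-2-enoate | CCOC(=O)/C=C/c1ccc(OCc2ccccc2)c(OC)c1 | intermediate
4 | (2E)-3-[4-(benzyloxy)-3-methoxyphenyl]prop-2-en-1-ol | OC/C=C/c1ccc(OCc2ccccc2)c(OC)c1 | intermediate
5 | [(2S,3S)-3-[4-(benzyloxy)-3-methoxyphenyl]oxiran-2-yl]methanol | OC[C@@H]1O[C@H]1c1ccc(OCc2ccccc2)c(OC)c1 | intermediate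
6 | diallyl propanedioate (diallyl malonate) | C=CCOC(=O)CC(=O)OCC=C | starting material
7 | diallyl 2-{[4-(benzyloxy)-3-methoxyphenyl]methylidene}propanedioate | C=CCOC(=O)C(=Cc1ccc(OCc2ccccc2)c(OC)c1)C(=O)OCC=C | intermediate
8 | diallyl 2-[(S)-[4-(benzyloxy)-3-methoxyphenyl]{[(2S,3S)-3-[4-(benzyloxy)-3-methoxyphenyl]oxiran-2-yl]methoxy}methyl]propanedioate (present as its potassium enolate; drawn as the C–H form) | C=CCOC(=O)C(C(=O)OCC=C)[C@@H](c1ccc(OCc2ccccc2)c(OC)c1)OC[C@@H]1O[C@H]1c1ccc(OCc2ccccc2)c(OC)c1 | intermediate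
9 | diallyl (2R,4R)-2-[4-(benzyloxy)-3-methoxyphenyl]-4-[(R)-[4-(benzyloxy)-3-methoxyphenyl](hydroxy)methyl]oxolane-3,3-dicarboxylate (present as its potassium alkoxide; drawn as the alcohol) | C=CCOC(=O)C1(C(=O)OCC=C)[C@@H](c2ccc(OCc3ccccc3)c(OC)c2)OC[C@@H]1[C@@H](O)c1ccc(OCc2ccccc2)c(OC)c1 | intermediate
10 | allyl (3R,3aR,6R,6aS)-3,6-bis[4-(benzyloxy)-3-methoxyphenyl]-1-oxotetrahydro-1H,3H-furo[3,4-c]furan-6a(6H)-carboxylate (cis-fused; C3 aryl endo, C6 aryl exo) | O=C1O[C@@H](c3ccc(OCc4ccccc4)c(OC)c3)[C@H]2CO[C@H](c5ccc(OCc6ccccc6)c(OC)c5)[C@@]12C(=O)OCC=C | intermediate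
11 | (3R,3aR,6R,6aS)-3,6-bis[4-(benzyloxy)-3-methoxyphenyl]-1-oxotetrahydro-1H,3H-furo[3,4-c]furan-6a(6H)-carboxylic acid | O=C1O[C@@H](c3ccc(OCc4ccccc4)c(OC)c3)[C@H]2CO[C@H](c5ccc(OCc6ccccc6)c(OC)c5)[C@@]12C(=O)O | intermediate
12 | (3R,3aR,6S,6aS)-3,6-bis[4-(benzyloxy)-3-methoxyphenyl]tetrahydro-1H,3H-furo[3,4-c]furan-1-one | O=C1O[C@@H](c3ccc(OCc4ccccc4)c(OC)c3)[C@H]2CO[C@H](c5ccc(OCc6ccccc6)c(OC)c5)[C@@H]12 | intermediate
13 | [(2S,3R,4R)-2-[4-(benzyloxy)-3-methoxyphenyl]-4-[(R)-[4-(benzyloxy)-3-methoxyphenyl](hydroxy)methyl]oxolan-3-yl]methanol | COc1cc([C@H]2OC[C@H]([C@@H](O)c3ccc(OCc4ccccc4)c(OC)c3)[C@@H]2CO)ccc1OCc1ccccc1 | intermediate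
14 | [(2S,3R,4R)-2-(4-hydroxy-3-methoxyphenyl)-4-[(R)-hydroxy(4-hydroxy-3-methoxyphenyl)methyl]oxolan-3-yl]methanol | COc1cc([C@H]2OC[C@H]([C@@H](O)c3ccc(O)c(OC)c3)[C@@H]2CO)ccc1O | target

**Step count**
Total: 8 steps. Longest linear sequence: 7 steps (1 → 3 → 4 → 5 → 10 → 12 → 13 → 14); step 4 is a one-step side branch.

**Three steps most likely to fail**

Step 5 is the main risk. The C7' ratio rests on a modest, unproven transition-state preference. The enolate could also attack the benzylic oxirane carbon (6-endo), and the epoxy alkoxide could undergo Payne rearrangement. The fallback builds the lactone first, so that the oxolane closes on a bicyclic scaffold whose endo face is already blocked by the C7 aryl. It sets out from 5, which is converted (TsCl, Et3N, cat. DMAP, CH2Cl2, 0 °C) into [(2S,3S)-3-[4-(benzyloxy)-3-methoxyphenyl]oxiran-2-yl]methyl 4-methylbenzenesulfonate F1. Treating F1 with the sodium enolate of 6 (NaH, THF/DMF, 0 → 50 °C) displaces the tosylate, opens the oxirane at C8 in a 3-exo step with inversion, and lactonizes. This gives, again with two rings formed in one flask, allyl (1R,4R,5S)-4-[4-(benzyloxy)-3-methoxyphenyl]-2-oxo-3-oxabicyclo[3.1.0]hexane-1-carboxylate F2. Ring expansion of F2 with aldehyde 1 and MgI2 (THF, 60 °C) then builds the oxolane: iodide opens the cyclopropane at its CH2, the magnesium enolate adds reversibly to 1, and the alkoxide displaces iodide. This extends known iodide-mediated cyclopropane ring expansions and is itself unproven. The fallback comes back to the route at 10.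

Step 3 is the second risk. The electron-rich aryl makes the epoxy alcohol prone to benzylic opening by tartrate, isopropanol or titanium, which can erode yield and ee. The fallback sets out from 4 and avoids Lewis acid altogether. Silylation (t-BuMe2SiCl, imidazole, DMF) gives tert-butyl{[(2E)-3-[4-(benzyloxy)-3-methoxyphenyl]prop-2-en-1-yl]oxy}dimethylsilane F3. Shi epoxidation in basic buffer then gives tert-butyl{[(2S,3S)-3-[4-(benzyloxy)-3-methoxyphenyl]oxiran-2-yl]methoxy}dimethylsilane F4. The conditions are 1,2:4,5-di-O-isopropylidene-β-L-erythro-2,3-hexodiulo-2,6-pyranose (the enantiomer of the fructose-derived ketone, made from L-sorbose), KHSO5, K2CO3 buffer at pH about 10.5, MeCN/dimethoxymethane/H2O, 0 °C. Desilylation with Bu4NF in THF at 0 °C comes back to the route at 5.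

Step 6 is the third risk. The hindered bridgehead acid may decarboxylate only at temperatures where the endo benzylic lactone C–O bond starts to ionize and C7 epimerizes. The fallback sets out from 10 and replaces thermal decarboxylation with a radical one. Deallylation at 25 °C (Pd(PPh3)4, morpholine, THF) is stopped at acid 11, which is isolated. Coupling with N-hydroxypyridine-2-thione (DCC, cat. DMAP, CH2Cl2, 0 °C, dark) gives the 2-thioxopyridin-1(2H)-yl ester of 11 (Barton ester, configuration as in 11) F5. Visible-light photolysis with t-BuSH (PhMe, 0–25 °C) expels CO2, and the bridgehead radical takes hydrogen on the convex face to give the cis-fused lactone. The fallback comes back to the route at 12.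

**Further compounds**
F1 | step 5 | [(2S,3S)-3-[4-(benzyloxy)-3-methoxyphenyl]oxiran-2-yl]methyl 4-methylbenzenesulfonate | Cc1ccc(cc1)S(=O)(=O)OC[C@@H]1O[C@H]1c1ccc(OCc2ccccc2)c(OC)c1
F2 | step 5 | allyl (1R,4R,5S)-4-[4-(benzyloxy)-3-methoxyphenyl]-2-oxo-3-oxabicyclo[3.1.0]hexane-1-carboxylate | O=C1O[C@@H](c3ccc(OCc4ccccc4)c(OC)c3)[C@H]2C[C@@]12C(=O)OCC=C
F3 | step 3 | tert-butyl{[(2E)-3-[4-(benzyloxy)-3-methoxyphenyl]prop-2-en-1-yl]oxy}dimethylsilane | CC(C)(C)[Si](C)(C)OC/C=C/c1ccc(OCc2ccccc2)c(OC)c1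
F4 | step 3 | tert-butyl{[(2S,3S)-3-[4-(benzyloxy)-3-methoxyphenyl]oxiran-2-yl]methoxy}dimethylsilane | CC(C)(C)[Si](C)(C)OC[C@@H]1O[C@H]1c1ccc(OCc2ccccc2)c(OC)c1
F5 | step 6 | 2-thioxopyridin-1(2H)-yl ester of acid 11 (Barton ester, configuration as in 11) | O=C1O[C@@H](c3ccc(OCc4ccccc4)c(OC)c3)[C@H]2CO[C@H](c5ccc(OCc6ccccc6)c(OC)c5)[C@@]12C(=O)ON1C=CC=CC1=S
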